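**Assumption:** the SMILES is read as the (3R,4S)-trans 3,4-diarylchroman ("chroman A") carrying a (3R)-3-arylchroman ("chroman B") on its C4 aryl ring; 2-bromo-3,3-diethoxyprop-1-ene and 3-(benzyloxy)phenol are taken as catalogue reagents.

## Retrosynthetic overview

1. Target ⇐ tetrabenzyl ether ⇐ C2-lactol of chroman A; benzyl is the only protecting group and is removed in the last step.
2. C3 of chroman B ⇐ ligand-controlled iridium hydrogenation of the corresponding 3-aryl-2H-chromene.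
3. Key step: both pyran rings close in one operation from a bis(ortho-hydroxybenzylic carbinol) through two ortho-quinone methides. Chroman A forms by amine-catalysed formal [4+2] with an arylacetaldehyde (C3–C4 and O1–C2 bonds, sets 3R,4S); chroman B forms by oxa-6π ring closure (O1–C2).
4. Bis-carbinol ⇐ dialdehyde (aryl aldehyde plus 2-arylacrolein) + two 3-(benzyloxy)phenols by ortho C-hydroxyalkylation, which makes both C4–C4a bonds.
5. Dialdehyde ⇐ 2,4-dihydroxy-6-methoxybenzaldehyde (benzylation, triflation, Negishi coupling with an acrolein α-anion equivalent); arylacetaldehyde ⇐ 2-hydroxy-4,5-dimethoxybenzaldehyde. No ring is made before the key step.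

## Route

**Step 1**
Reactants: 1 2,4-dihydroxy-6-methoxybenzaldehyde
Product: 2 4-(benzyloxy)-2-hydroxy-6-methoxybenzaldehyde
Conditions: BnBr (1.05 equiv), K2CO3, acetone, 50 °C
Reagents that add atoms: benzyl bromide, BrCc1ccccc1
Why: Williamson etherification; the 2-OH is hydrogen-bonded to the formyl group and stays free, so only the 4-OH is benzylated.

**Step 2**
Reactants: 2 4-(benzyloxy)-2-hydroxy-6-methoxybenzaldehyde
Product: 3 5-(benzyloxy)-2-formyl-3-methoxyphenyl trifluoromethanesulfonate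
Conditions: Tf2O, pyridine, CH2Cl2, 0 °C
Reagents that add atoms: trifluoromethanesulfonic anhydride, O=S(=O)(OS(=O)(=O)C(F)(F)F)C(F)(F)F
Why: O-sulfonylation of the remaining phenol turns it into a cross-coupling handle at the carbon that will carry chroman B.

**Step 3**
Reactants: 3 5-(benzyloxy)-2-formyl-3-methoxyphenyl trifluoromethanesulfonate; 4 2-bromo-3,3-diethoxyprop-1-ene
Product: 8 2-[5-(benzyloxy)-2-formyl-3-methoxyphenyl]prop-2-enal, via (3,3-diethoxyprop-1-en-2-yl)lithium 5 (not isolated), via chloro(3,3-diethoxyprop-1-en-2-yl)zinc 6 (not isolated), via 4-(benzyloxy)-2-(3,3-diethoxyprop-1-en-2-yl)-6-methoxybenzaldehyde 7 (not isolated)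
Conditions: 4, n-BuLi, THF, −78 °C; ZnCl2, −78 °C to rt; 3, Pd(PPh3)4 (5 mol%), 50 °C; then 1 M HCl, THF, 0 °C
Reagents that add atoms: water, O
Why: Bromine–lithium exchange, transmetalation to zinc and Negishi coupling (the organozinc tolerates the aryl aldehyde) install an acrolein α-anion equivalent; mild acetal hydrolysis then frees the 2-arylacrolein.

**Step 4**
Reactants: 8 2-[5-(benzyloxy)-2-formyl-3-methoxyphenyl]prop-2-enal; 9 3-(benzyloxy)phenol
Product: 11 5-(benzyloxy)-2-[{4-(benzyloxy)-2-[3-(4-(benzyloxy)-2-hydroxyphenyl)-3-hydroxyprop-1-en-2-yl]-6-methoxyphenyl}(hydroxy)methyl]phenol (diastereomer mixture at the two carbinol carbons), via bromomagnesium 3-(benzyloxy)phenoxide 10 (not isolated)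
Conditions: 9 (2.5 equiv), EtMgBr (2.5 equiv), Et2O, 0 °C; solvent change to CH2Cl2; 8, 0 °C to rt; pH 7 buffer
Reagents that add atoms: none
Why: Chelation-controlled ortho-specific C-hydroxyalkylation of a magnesium phenoxide (Casiraghi-type 1,2-addition) attacks both aldehydes at the less hindered ortho carbon para to OBn; the two new carbinol centres are erased in step 7.

**Step 5**
Reactants: 12 2-hydroxy-4,5-dimethoxybenzaldehyde
Product: 13 2-(benzyloxy)-4,5-dimethoxybenzaldehyde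
Conditions: BnBr, K2CO3, DMF, rt
Reagents that add atoms: benzyl bromide, BrCc1ccccc1
Why: Williamson etherification; masking this phenol stops it from competing with the chroman A phenol for the aldehyde carbon in step 7.

**Step 6**
Reactants: 13 2-(benzyloxy)-4,5-dimethoxybenzaldehyde
Product: 15 [2-(benzyloxy)-4,5-dimethoxyphenyl]acetaldehyde, via 1-(benzyloxy)-4,5-dimethoxy-2-(2-methoxyethenyl)benzene 14 (not isolated)
Conditions: Ph3P(CH2OMe)Cl, KOtBu, THF, 0 °C; then 2 M HCl, THF, rt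
Reagents that add atoms: (methoxymethyl)triphenylphosphonium chloride, COC[P+](c1ccccc1)(c1ccccc1)c1ccccc1.[Cl-]; water, O
Why: Wittig methoxymethylenation followed by enol ether hydrolysis gives the one-carbon homologated arylacetaldehyde.

**Step 7 (key step)**
Reactants: 11 bis-carbinol from step 4; 15 [2-(benzyloxy)-4,5-dimethoxyphenyl]acetaldehyde
Product: 17 (3R,4S)-7-(benzyloxy)-4-{4-(benzyloxy)-2-[7-(benzyloxy)-2H-chromen-3-yl]-6-methoxyphenyl}-3-[2-(benzyloxy)-4,5-dimethoxyphenyl]-3,4-dihydro-2H-chromen-2-ol (C2 epimer mixture), via bis(ortho-quinone methide) 16 (not isolated)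
Conditions: 15 (2 equiv, slow addition), (R)-2-[diphenyl(trimethylsilyloxy)methyl]pyrrolidine (20 mol%), 3,5-dinitrobenzoic acid (30 mol%), CHCl3, 0 °C to rt, then 40 °C
Reagents that add atoms: none
Why: Proposed new method: the acid ionises both ortho-hydroxybenzylic carbinols of 11 to ortho-quinone methides (16). The vinyl-substituted one closes at once by oxa-6π electrocyclisation to the 2H-chromene of chroman B. The diaryl one is attacked by the E-enamine of 15 on its Re face (the face left open by the (R)-catalyst) in an endo formal [4+2] (Michael addition then hemiacetalisation), which sets C3 as R and places the C4 aryl trans (4S); trans is also the thermodynamic arrangement. The closest known reactions are the amine/acid-catalysed α-alkylation of aldehydes with in situ ortho-quinone methides to trans-chroman-2-ols and the acid-mediated cyclodehydration of 2-(1-hydroxyallyl)phenols to 2H-chromenes. The catalyst sense is assigned from the usual enamine shielding model and should be confirmed on a model; the (S)-catalyst is equally available.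

**Step 8**
Reactants: 17 lactol–chromene from step 7
Product: 18 (3R,4S)-7-(benzyloxy)-4-{4-(benzyloxy)-2-[(3R)-7-(benzyloxy)-3,4-dihydro-2H-chromen-3-yl]-6-methoxyphenyl}-3-[2-(benzyloxy)-4,5-dimethoxyphenyl]-3,4-dihydro-2H-chromen-2-ol (C2 epimer mixture)
Conditions: H2 (50 bar), [Ir(cod)((4S,5S)-ThrePHOX)][B(C6H3(CF3)2)4] (2 mol%), CH2Cl2, rt
Reagents that add atoms: none
Why: Ligand-controlled asymmetric hydrogenation of the trisubstituted aryl alkene by a cationic monovalent iridium N,P complex sets C3 of chroman B as R. The (4S,5S) ligand is chosen by analogy with simple 3-aryl-2H-chromenes (assigned from recall, to be confirmed). It is run before any Lewis acid step because the chromene would otherwise be reduced without stereocontrol.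

**Step 9**
Reactants: 18 lactol from step 8
Product: 19 (3R,4S)-7-(benzyloxy)-4-{4-(benzyloxy)-2-[(3R)-7-(benzyloxy)-3,4-dihydro-2H-chromen-3-yl]-6-methoxyphenyl}-3-[2-(benzyloxy)-4,5-dimethoxyphenyl]-3,4-dihydro-2H-chromene
Conditions: Et3SiH (3 equiv), BF3·OEt2 (2 equiv), CH2Cl2, −78 to −20 °C
Reagents that add atoms: none
Why: Ionic hydrogenation of the lactol through its cyclic oxocarbenium ion turns C2 into CH2; C4 is untouched and C3 stays in the favoured trans arrangement.

**Step 10**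
Reactants: 19 tetrabenzyl ether from step 9
Product: 20 (3R,4S)-4-{4-hydroxy-2-[(3R)-7-hydroxy-3,4-dihydro-2H-chromen-3-yl]-6-methoxyphenyl}-3-(2-hydroxy-4,5-dimethoxyphenyl)-3,4-dihydro-2H-chromen-7-ol (target)
Conditions: H2 (1 atm), 10% Pd/C, EtOAc/MeOH, rt
Reagents that add atoms: none
Why: Hydrogenolysis removes the four O-benzyl groups; methyl ethers, the chroman C–O bonds and the three stereocentres are not affected.

## Compound list

1 | 2,4-dihydroxy-6-methoxybenzaldehyde | COc1cc(O)cc(O)c1C=O | starting material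
2 | 4-(benzyloxy)-2-hydroxy-6-methoxybenzaldehyde | COc1cc(OCc2ccccc2)cc(O)c1C=O | intermediate
3 | 5-(benzyloxy)-2-formyl-3-methoxyphenyl trifluoromethanesulfonate | COc1cc(OCc2ccccc2)cc(OS(=O)(=O)C(F)(F)F)c1C=O | intermediate
4 | 2-bromo-3,3-diethoxyprop-1-ene | C=C(Br)C(OCC)OCC | starting material
5 | (3,3-diethoxyprop-1-en-2-yl)lithium | [Li]C(=C)C(OCC)OCC | intermediate
6 | chloro(3,3-diethoxyprop-1-en-2-yl)zinc | Cl[Zn]C(=C)C(OCC)OCC | intermediate
7 | 4-(benzyloxy)-2-(3,3-diethoxyprop-1-en-2-yl)-6-methoxybenzaldehyde | COc1cc(OCc2ccccc2)cc(C(=C)C(OCC)OCC)c1C=O | intermediate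
8 | 2-[5-(benzyloxy)-2-formyl-3-methoxyphenyl]prop-2-enal | COc1cc(OCc2ccccc2)cc(C(=C)C=O)c1C=O | intermediate
9 | 3-(benzyloxy)phenol | Oc1cccc(OCc2ccccc2)c1 | starting material
10 | bromomagnesium 3-(benzyloxy)phenoxide | Br[Mg]Oc1cccc(OCc2ccccc2)c1 | intermediate
11 | 5-(benzyloxy)-2-[{4-(benzyloxy)-2-[3-(4-(benzyloxy)-2-hydroxyphenyl)-3-hydroxyprop-1-en-2-yl]-6-methoxyphenyl}(hydroxy)methyl]phenol, carbinol centres unassigned | COc1cc(OCc2ccccc2)cc(C(=C)C(O)c2ccc(OCc3ccccc3)cc2O)c1C(O)c1ccc(OCc2ccccc2)cc1O | intermediate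
12 | 2-hydroxy-4,5-dimethoxybenzaldehyde | COc1cc(O)c(C=O)cc1OC | starting material
13 | 2-(benzyloxy)-4,5-dimethoxybenzaldehyde | COc1cc(OCc2ccccc2)c(C=O)cc1OC | intermediate
14 | 1-(benzyloxy)-4,5-dimethoxy-2-(2-methoxyethenyl)benzene (E/Z mixture) | COC=Cc1cc(OC)c(OC)cc1OCc1ccccc1 | intermediate
15 | [2-(benzyloxy)-4,5-dimethoxyphenyl]acetaldehyde | COc1cc(OCc2ccccc2)c(CC=O)cc1OC | intermediate
16 | bis(ortho-quinone methide) from 11 by loss of two waters; both carbinol carbons become exocyclic C=C of 6-methylidenecyclohexa-2,4-dien-1-ones | COc1cc(OCc2ccccc2)cc(C(=C)C=C2C=CC(OCc3ccccc3)=CC2=O)c1C=C1C=CC(OCc2ccccc2)=CC1=O | intermediate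
17 | (3R,4S)-7-(benzyloxy)-4-{4-(benzyloxy)-2-[7-(benzyloxy)-2H-chromen-3-yl]-6-methoxyphenyl}-3-[2-(benzyloxy)-4,5-dimethoxyphenyl]-3,4-dihydro-2H-chromen-2-ol, C2 epimers | COc1cc(OCc2ccccc2)c([C@@H]3C(O)Oc4cc(OCc5ccccc5)ccc4[C@H]3c3c(OC)cc(OCc4ccccc4)cc3C3=Cc4ccc(OCc5ccccc5)cc4OC3)cc1OC | intermediate
18 | (3R,4S)-7-(benzyloxy)-4-{4-(benzyloxy)-2-[(3R)-7-(benzyloxy)-3,4-dihydro-2H-chromen-3-yl]-6-methoxyphenyl}-3-[2-(benzyloxy)-4,5-dimethoxyphenyl]-3,4-dihydro-2H-chromen-2-ol, C2 epimers | COc1cc(OCc2ccccc2)c([C@@H]3C(O)Oc4cc(OCc5ccccc5)ccc4[C@H]3c3c(OC)cc(OCc4ccccc4)cc3[C@@H]3COc4cc(OCc5ccccc5)ccc4C3)cc1OC | intermediate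
19 | (3R,4S)-7-(benzyloxy)-4-{4-(benzyloxy)-2-[(3R)-7-(benzyloxy)-3,4-dihydro-2H-chromen-3-yl]-6-methoxyphenyl}-3-[2-(benzyloxy)-4,5-dimethoxyphenyl]-3,4-dihydro-2H-chromene | COc1cc(OCc2ccccc2)c([C@@H]3COc4cc(OCc5ccccc5)ccc4[C@H]3c3c(OC)cc(OCc4ccccc4)cc3[C@@H]3COc4cc(OCc5ccccc5)ccc4C3)cc1OC | intermediate
20 | (3R,4S)-4-{4-hydroxy-2-[(3R)-7-hydroxy-3,4-dihydro-2H-chromen-3-yl]-6-methoxyphenyl}-3-(2-hydroxy-4,5-dimethoxyphenyl)-3,4-dihydro-2H-chromen-7-ol | COc1cc(O)c([C@@H]2COc3cc(O)ccc3[C@H]2c2c(OC)cc(O)cc2[C@@H]2COc3cc(O)ccc3C2)cc1OC | target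

## Step count and risk

Total steps: 10. Longest linear sequence: 8 (steps 1, 2, 3, 4, 7, 8, 9, 10 from compound 1); steps 5 and 6 form the side branch that joins at step 7.

**Most likely to fail: step 7.** The diaryl quinone methide may be lost to cationic side reactions, the arylacetaldehyde may self-condense, or the silyl ether catalyst may not survive the acid. The fallback sets out from 11 and from the enol ether 14 (isolated as its E isomer instead of being hydrolysed) and comes back at 19. A chiral phosphoric acid, TRIP (10 mol%, CHCl3, −20 °C to rt; enantiomer chosen by trial to give (3R,4S)-F1), replaces the amine/acid pair. The acid alone forms both quinone methides. The diaryl one is taken up by the enol ether in an ion-pair-controlled inverse-demand hetero-Diels–Alder reaction, and the vinyl one still closes by electrocyclisation. This gives the 2-methoxy acetal (3R,4S)-7-(benzyloxy)-4-{4-(benzyloxy)-2-[7-(benzyloxy)-2H-chromen-3-yl]-6-methoxyphenyl}-3-[2-(benzyloxy)-4,5-dimethoxyphenyl]-2-methoxy-3,4-dihydro-2H-chromene F1. Hydrogenation as in step 8 gives the saturated acetal (3R,4S)-7-(benzyloxy)-4-{4-(benzyloxy)-2-[(3R)-7-(benzyloxy)-3,4-dihydro-2H-chromen-3-yl]-6-methoxyphenyl}-3-[2-(benzyloxy)-4,5-dimethoxyphenyl]-2-methoxy-3,4-dihydro-2H-chromene F2. Et3SiH/BF3·OEt2 then removes the methoxy group to give 19.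

**Second: step 8.** The alkene carries a very bulky ortho-substituted aryl group, so rate and facial sense are uncertain. The fallback sets out from 17 and comes back at 19. Et3SiH (6 equiv) and CF3CO2H in CH2Cl2 at 0 °C reduce the lactol and, through the benzyloxy-stabilised C4 cation, the chromene in one ionic hydrogenation without control at the new centre. This gives 19 together with its epimer (3R,4S)-7-(benzyloxy)-4-{4-(benzyloxy)-2-[(3S)-7-(benzyloxy)-3,4-dihydro-2H-chromen-3-yl]-6-methoxyphenyl}-3-[2-(benzyloxy)-4,5-dimethoxyphenyl]-3,4-dihydro-2H-chromene F3. The two diastereomers are separated by preparative HPLC and 19 is carried on.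

**Third: step 4.** The aryl aldehyde is flanked by two ortho substituents, and the acrolein can polymerise or take up a second phenol. The fallback sets out from 7 and comes back at 11. Commercial 5-(benzyloxy)-2-bromophenol is silylated (i-Pr3SiCl, imidazole, DMF) to [5-(benzyloxy)-2-bromophenoxy]tri(propan-2-yl)silane F4. Bromine–lithium exchange (n-BuLi, THF, −78 °C) gives {4-(benzyloxy)-2-[tri(propan-2-yl)silyloxy]phenyl}lithium F5. Two equivalents add to both aldehyde groups of 8 at −78 °C to give the bis(silyl ether) of 11, F6. Bu4NF in THF at 0 °C frees the two phenols and gives 11.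

## Further compounds

F1 | step 7 | (3R,4S)-7-(benzyloxy)-4-{4-(benzyloxy)-2-[7-(benzyloxy)-2H-chromen-3-yl]-6-methoxyphenyl}-3-[2-(benzyloxy)-4,5-dimethoxyphenyl]-2-methoxy-3,4-dihydro-2H-chromene | COc1cc(OCc2ccccc2)c([C@@H]3C(OC)Oc4cc(OCc5ccccc5)ccc4[C@H]3c3c(OC)cc(OCc4ccccc4)cc3C3=Cc4ccc(OCc5ccccc5)cc4OC3)cc1OC
F2 | step 7 | (3R,4S)-7-(benzyloxy)-4-{4-(benzyloxy)-2-[(3R)-7-(benzyloxy)-3,4-dihydro-2H-chromen-3-yl]-6-methoxyphenyl}-3-[2-(benzyloxy)-4,5-dimethoxyphenyl]-2-methoxy-3,4-dihydro-2H-chromene | COc1cc(OCc2ccccc2)c([C@@H]3C(OC)Oc4cc(OCc5ccccc5)ccc4[C@H]3c3c(OC)cc(OCc4ccccc4)cc3[C@@H]3COc4cc(OCc5ccccc5)ccc4C3)cc1OC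
F3 | step 8 | (3R,4S)-7-(benzyloxy)-4-{4-(benzyloxy)-2-[(3S)-7-(benzyloxy)-3,4-dihydro-2H-chromen-3-yl]-6-methoxyphenyl}-3-[2-(benzyloxy)-4,5-dimethoxyphenyl]-3,4-dihydro-2H-chromene | COc1cc(OCc2ccccc2)c([C@@H]3COc4cc(OCc5ccccc5)ccc4[C@H]3c3c(OC)cc(OCc4ccccc4)cc3[C@H]3COc4cc(OCc5ccccc5)ccc4C3)cc1OC
F4 | step 4 | [5-(benzyloxy)-2-bromophenoxy]tri(propan-2-yl)silane | CC(C)[Si](C(C)C)(C(C)C)Oc1cc(OCc2ccccc2)ccc1Br
F5 | step 4 | {4-(benzyloxy)-2-[tri(propan-2-yl)silyloxy]phenyl}lithium | CC(C)[Si](C(C)C)(C(C)C)Oc1cc(OCc2ccccc2)ccc1[Li]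
F6 | step 4 | bis[tri(propan-2-yl)silyl] ether of 11 at its two phenol oxygens | COc1cc(OCc2ccccc2)cc(C(=C)C(O)c2ccc(OCc3ccccc3)cc2O[Si](C(C)C)(C(C)C)C(C)C)c1C(O)c1ccc(OCc2ccccc2)cc1O[Si](C(C)C)(C(C)C)C(C)C
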